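## Retrosynthetic overview
- The only ring, the tetrahydrofuran, is formed last. A DDQ dehydrogenative oxa-cyclization through a p-quinone methide closes the C7–O bond. This dearomatizes one phenol ring transiently and desymmetrizes the C2-symmetric (8R,8'R)-diol 5,5'-dimethoxysecoisolariciresinol.
- C8 and C8' are carried in from that diol and are already set as R,R. The C8 CH2OH and C8' CH2Ar substituents end up cis on the ring. The ring closure sets only C7, with the aryl group trans to the C8 CH2OH.
- The C2-symmetric diol comes from LiBH4 cleavage of a bis-imide. The bis-imide comes from oxidative homocoupling of two molecules of an (S)-4-benzyloxazolidinone imide enolate, which forms the C8–C8' bond and sets both stereocentres.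
- The imide comes from TBS-protected dihydrosinapic acid, which comes from sinapic acid.

Assumptions: sinapic acid and (S)-4-benzyloxazolidin-2-one are commercial. The Evans facial sense (electrophile anti to the 4-benzyl group) carries over to the enolate homocoupling, so the (S)-auxiliary gives the (R,R)-dimer.

## Route

**Step 1**
Reactants: 1, (E)-sinapic acid (3-(4-hydroxy-3,5-dimethoxyphenyl)acrylic acid)
Product: 2, 3-(4-hydroxy-3,5-dimethoxyphenyl)propanoic acid (dihydrosinapic acid)
Conditions: H2 (1 atm), 10% Pd/C, MeOH, rt
Reagents that add atoms: none (H2 adds only hydrogen)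
Why: Catalytic hydrogenation reduces the cinnamic C=C chemoselectively, and no stereocentre is formed.

**Step 2**
Reactants: 2
Product: 3, 3-(4-(tert-butyldimethylsilyloxy)-3,5-dimethoxyphenyl)propanoic acid
Conditions: TBSCl (2.3 equiv), imidazole, DMF, rt; then THF/H2O/AcOH (5:2:1), rt, 30 min (hydrolyses the silyl ester only)
Reagents that add atoms: TBSCl, CC(C)(C)[Si](C)(C)Cl (one TBS group is retained, on the phenol)
Why: Silylation masks the phenol so that it survives the enolate and Fe(III) oxidation, and the labile silyl ester is cleaved under mild acidic aqueous conditions. The hindered 2,6-dimethoxyaryl silyl ether is retained, leaving the free acid.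

**Step 3**
Reactants: 3; 4, (S)-4-benzyloxazolidin-2-one
Product: 5, (S)-4-benzyl-3-[3-(4-TBSO-3,5-dimethoxyphenyl)propanoyl]oxazolidin-2-one
Conditions: PivCl, Et3N, THF, 0 °C; then 4, LiCl, rt
Reagents that add atoms: none (the pivaloyl group of the mixed anhydride is lost)
Why: Acylation through the mixed pivalic anhydride (Ager-type imide formation) attaches the Evans auxiliary, which is the stereocontrol element.

**Step 4**
Reactants: 5 (two molecules; 2 × 5 − 2 H = 6)
Product: 6, (2R,3R)-2,3-bis(4-TBSO-3,5-dimethoxybenzyl)-1,4-bis[(S)-4-benzyl-2-oxooxazolidin-3-yl]butane-1,4-dione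
Conditions: LiHMDS (1.05 equiv relative to 5), THF, –78 °C, 1 h; then Fe(acac)3 (1.1 equiv relative to 5), –78 °C → 0 °C
Reagents that add atoms: none (Li and Fe are not retained; Fe(III) is only a one-electron oxidant)
Why: Oxidative homocoupling of the chelated Z-imide enolate joins two α-carbons to form the C8–C8' bond. Each α-carbon reacts on the face anti to the 4-benzyl group, so the homochiral pairing gives the C2-symmetric (R,R)-dimer, and the (R,S) and (S,S) diastereomers are removed by chromatography.

**Step 5**
Reactants: 6
Product: 7, (2R,3R)-2,3-bis(4-TBSO-3,5-dimethoxybenzyl)butane-1,4-diol (auxiliary 4 is recovered)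
Conditions: LiBH4 (6 equiv), MeOH (2 equiv per imide), Et2O/THF, 0 °C → rt
Reagents that add atoms: none (LiBH4 adds only hydrogen)
Why: Exocyclic (Evans) reductive cleavage converts both imides to primary alcohols without touching the α-stereocentres or the aryl silyl ethers. The descriptors stay R,R because the CIP priority order (C1 > C3 > CH2Ar) is the same in 6 and 7.

**Step 6**
Reactants: 7
Product: 8, (2R,3R)-2,3-bis(4-hydroxy-3,5-dimethoxybenzyl)butane-1,4-diol ((–)-5,5'-dimethoxysecoisolariciresinol)
Conditions: TBAF (2.2 equiv), AcOH (2.2 equiv), THF, 0 °C, N2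
Reagents that add atoms: none (TBS groups are removed)
Why: Fluoride desilylation frees the para-hydroxyls that the quinone-methide step requires, and buffering with AcOH limits phenoxide air oxidation. No stereocentre is touched.

**Step 7**
Reactants: 8
Product: 9, (+)-(7S,8R,8'R)-5,5'-dimethoxylariciresinol (target)
Conditions: DDQ (0.95 equiv), CH2Cl2 (0.01 M), 4 Å MS, –10 → 0 °C, 1 h; then aq. NaHCO3 work-up and chromatography (unreacted diol 8 recycled)
Reagents that add atoms: none (DDQ leaves as DDQH2, so the net change is loss of H2)
Why: Proposed new method: DDQ abstracts hydride from a benzylic C7–H para to a free phenol, giving a dearomatized p-quinone methide. The C9'–OH on the other arm adds 5-exo to the methide carbon (intramolecular oxa-Michael), and the ring rearomatizes. C8 and C8' are already fixed as R,R, so only C7 is created, and it takes the 7,8-trans arrangement (7S), with the aryl trans to the C8 CH2OH and on the opposite face to the cis-disposed C8/C8' substituents. The two arms are equivalent by C2 symmetry, so one mono-cyclized product forms. The closest known chemistry is DDQ benzylic C–H activation of 4-alkylphenols and alcohol addition to p-quinone methides. High dilution and substoichiometric DDQ suppress dimerization and a second cyclization to the furofuran (syringaresinol type).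

## Compound list
1 | (E)-sinapic acid | COc1cc(/C=C/C(=O)O)cc(OC)c1O | starting material
2 | 3-(4-hydroxy-3,5-dimethoxyphenyl)propanoic acid | COc1cc(CCC(=O)O)cc(OC)c1O | intermediate
3 | 3-(4-TBSO-3,5-dimethoxyphenyl)propanoic acid | COc1cc(CCC(=O)O)cc(OC)c1O[Si](C)(C)C(C)(C)C | intermediate
4 | (S)-4-benzyloxazolidin-2-one | C1[C@@H](NC(=O)O1)Cc1ccccc1 | starting material
5 | (S)-4-benzyl-3-[3-(4-TBSO-3,5-dimethoxyphenyl)propanoyl]oxazolidin-2-one | O=C(CCc1cc(OC)c(O[Si](C)(C)C(C)(C)C)c(OC)c1)N1C(=O)OC[C@@H]1Cc1ccccc1 | intermediate
6 | (2R,3R)-2,3-bis(4-TBSO-3,5-dimethoxybenzyl)-1,4-bis[(S)-4-benzyl-2-oxooxazolidin-3-yl]butane-1,4-dione | O=C(N1C(=O)OC[C@@H]1Cc1ccccc1)[C@H](Cc1cc(OC)c(O[Si](C)(C)C(C)(C)C)c(OC)c1)[C@@H](Cc1cc(OC)c(O[Si](C)(C)C(C)(C)C)c(OC)c1)C(=O)N1C(=O)OC[C@@H]1Cc1ccccc1 | intermediate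
7 | (2R,3R)-2,3-bis(4-TBSO-3,5-dimethoxybenzyl)butane-1,4-diol | OC[C@H](Cc1cc(OC)c(O[Si](C)(C)C(C)(C)C)c(OC)c1)[C@H](CO)Cc1cc(OC)c(O[Si](C)(C)C(C)(C)C)c(OC)c1 | intermediate
8 | (2R,3R)-2,3-bis(4-hydroxy-3,5-dimethoxybenzyl)butane-1,4-diol | OC[C@H](Cc1cc(OC)c(O)c(OC)c1)[C@H](CO)Cc1cc(OC)c(O)c(OC)c1 | intermediate
9 | (+)-(7S,8R,8'R)-5,5'-dimethoxylariciresinol | COc1cc(C[C@H]2CO[C@H](c3cc(OC)c(O)c(OC)c3)[C@H]2CO)cc(OC)c1O | target

## Step count
Total steps: 7. Longest linear sequence: 7 (from sinapic acid).

## Three steps most likely to fail
1. **Step 7 (DDQ cyclization).** Over-oxidation to the furofuran (syringaresinol type), phenol coupling, or poor 7S selectivity could all occur.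
   Fallback: oxidize 8 with 2 equiv DDQ to the cis-fused bis-THF (furofuran), then do a partial Pd/C hydrogenolysis of one benzylic C–O bond with recycling of over-reduced material. This cleaves at C7' and leaves C7 untouched, so it gives the 7S mono-THF.
2. **Step 4 (imide homocoupling).** The yield and diastereoselectivity of the Fe(III)-mediated dimerization are extrapolated from known imide enolate couplings.
   Fallback: build C8–C8' by a different route. Do a Stobbe condensation of TBS-protected syringaldehyde with diethyl succinate, then Ru-catalysed asymmetric hydrogenation to a single 2-benzylsuccinate half ester. Convert that to the butyrolactone, alkylate its enolate with the benzyl bromide to give the trans-dibenzylbutyrolactone, and open the lactone with LiAlH4 to the (R,R)-diol.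
3. **Step 5 (LiBH4 cleavage of the hindered α,α'-branched bis-imide).** Incomplete reduction or endocyclic cleavage of the oxazolidinone is possible.
   Fallback: transesterify the bis-imide with Ti(OiPr)4/BnOH to the (R,R)-dibenzyl diester, which avoids direct hydride attack on the imide and does not epimerize the α-centres. Then reduce with LiAlH4 to diol 7 (or directly to 8 if the aryl silyl ethers are cleaved).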